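## Retrosynthetic overview
1. The target comes from removal of three MOM groups and one acetate from an E-stilbene. That stilbene is made by Horner–Wadsworth–Emmons (HWE) coupling of a (2R,3R)-benzodioxane-6-carbaldehyde with a 3,5-bis(MOM-oxy)benzyl phosphonate.
2. The 1,4-dioxane ring is closed by an intramolecular Mitsunobu reaction forming O4'–C8 with inversion. The primary C9–OH of the phenol/secondary-alcohol precursor is first masked by a lipase-catalysed regioselective acetylation.
3. That precursor comes from forming O3'–C7 by SN2 opening (inversion) of a (2S,3S)-3-arylglycidol with 4-O-allyl protocatechualdehyde. Two inversions on a trans-epoxide give the trans-(R,R) ring.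
4. The epoxy alcohol comes from catalytic Sharpless asymmetric epoxidation of MOM-protected sinapyl alcohol, itself made from syringaldehyde by HWE and DIBAL-H reduction.
5. Ring order: all three arenes are purchased; the oxirane forms in step 4 (transient) and the 1,4-dioxane in step 9.

Assumption: the SMILES encodes the trans-(2R,3R)-benzodioxane with an E-alkene. Lignan locants are used below: C7 = ArCH–O, C8 = CH–CH2OH, C9 = CH2OH. The catalytic ligand and the enzyme are treated as catalysts, not starting materials.

## Route

**Step 1**
Reactants: 1, syringaldehyde (4-hydroxy-3,5-dimethoxybenzaldehyde)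
Product: 2, 3,5-dimethoxy-4-(methoxymethoxy)benzaldehyde
Conditions: MOMCl (1.5 equiv), i-Pr2NEt, CH2Cl2, 0 °C → rt
Reagents that add atoms: chloromethyl methyl ether (MOMCl), COCCl
Why: Williamson-type O-alkylation (MOM protection) works because the para-formyl phenol is acidic enough for an amine base, and the acetal survives every basic, hydride, Ti, Pd and enzymatic step until its planned removal in step 16.

**Step 2**
Reactants: 2; 3, triethyl phosphonoacetate
Product: 4, ethyl (E)-3-[3,5-dimethoxy-4-(methoxymethoxy)phenyl]prop-2-enoate
Conditions: NaH, THF, 0 °C → rt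
Reagents that add atoms: triethyl phosphonoacetate (3), CCOC(=O)CP(=O)(OCC)OCC
Why: Horner–Wadsworth–Emmons olefination with a stabilised phosphonate gives the E-cinnamate (>20:1), and this geometry later becomes the trans ring.

**Step 3**
Reactants: 4
Product: 5, (E)-3-[3,5-dimethoxy-4-(methoxymethoxy)phenyl]prop-2-en-1-ol (MOM-sinapyl alcohol)
Conditions: DIBAL-H (2.3 equiv), CH2Cl2, −78 °C; Rochelle salt work-up
Reagents that add atoms: none
Why: DIBAL-H 1,2-reduction of the conjugated ester stops at the allylic alcohol without touching the alkene, the aryl ethers or the MOM acetal.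

**Step 4**
Reactants: 5
Product: 6, [(2S,3S)-3-[3,5-dimethoxy-4-(methoxymethoxy)phenyl]oxiran-2-yl]methanol
Conditions: Ti(Oi-Pr)4 (10 mol %), L-(+)-DIPT (14 mol %), t-BuOOH (2 equiv, decane), 4 Å MS, CH2Cl2, −20 °C; NaOH/brine work-up; Et3N-deactivated silica
Reagents that add atoms: tert-butyl hydroperoxide, CC(C)(C)OO
Why: In the Katsuki–Sharpless asymmetric epoxidation the catalytic Ti/L-(+)-tartrate complex delivers oxygen to the face that gives the (2S,3S)-epoxide, as for E-cinnamyl alcohols generally (typically ≥95% ee), which creates both stereocentres from an achiral alkene, and the basic work-up protects the benzylic epoxide.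

**Step 5**
Reactants: 7, 3,4-dihydroxybenzaldehyde
Product: 8, 4-(allyloxy)-3-hydroxybenzaldehyde
Conditions: allyl bromide (1.0 equiv), NaHCO3, NaI (cat.), DMF, 40 °C
Reagents that add atoms: allyl bromide, C=CCBr
Why: This regioselective Williamson etherification works because only the 4-OH (para to CHO, pKa about 7) is ionised by bicarbonate, so O4 is masked and O3 stays free as the nucleophile.

**Step 6**
Reactants: 6; 8 (1.5 equiv)
Product: 9, 4-(allyloxy)-3-{[(1R,2S)-1-[3,5-dimethoxy-4-(methoxymethoxy)phenyl]-2,3-dihydroxypropyl]oxy}benzaldehyde (C7 R, C8 S)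
Conditions: Cs2CO3 (0.5 equiv), DMF, 70 °C
Reagents that add atoms: 8 (reactant), C=CCOc1ccc(C=O)cc1O
Why: In this base-mediated SN2 epoxide opening the phenoxide attacks the aryl-activated benzylic carbon with inversion (C7 S→R) while the C8–O bond is untouched, and keeping phenol in excess over base and avoiding Lewis acid suppresses Payne rearrangement and SN1 leakage.

**Step 7**
Reactants: 9
Product: 10, 3-{[(1R,2S)-1-[3,5-dimethoxy-4-(methoxymethoxy)phenyl]-2,3-dihydroxypropyl]oxy}-4-hydroxybenzaldehyde
Conditions: Pd(PPh3)4 (3 mol %), K2CO3, MeOH, rt, degassed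
Reagents that add atoms: none
Why: In this Tsuji–Trost-type deallylation Pd(0) ionises the aryl allyl ether (the aryloxide para to CHO is a good leaving group) and methanol scavenges the π-allyl, which leaves the MOM group, aldehyde, diol and benzylic aryl ether intact.

**Step 8**
Reactants: 10
Product: 11, (2S,3R)-3-[3,5-dimethoxy-4-(methoxymethoxy)phenyl]-3-(5-formyl-2-hydroxyphenoxy)-2-hydroxypropyl acetate
Conditions: lipase (immobilised Candida antarctica lipase B, Novozym 435), vinyl acetate (5 equiv), MTBE/THF, 35 °C; filter off enzyme
Reagents that add atoms: vinyl acetate, CC(=O)OC=C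
Why: In this irreversible transesterification the lipase (a serine hydrolase) acylates only the unhindered primary C9–OH and leaves the acidic phenol and the hindered C8–OH free, a selectivity that chemical acylation or silylation (phenol first) cannot give and that ensures only C8–OH can be activated in step 9, with no stereocentre touched.

**Step 9**
Reactants: 11
Product: 12, [(2R,3R)-3-[3,5-dimethoxy-4-(methoxymethoxy)phenyl]-6-formyl-2,3-dihydro-1,4-benzodioxin-2-yl]methyl acetate
Conditions: PPh3 (1.5 equiv), DIAD (1.5 equiv), THF (0.02 M), 0 °C → rt; check ee by chiral HPLC and recrystallise if needed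
Reagents that add atoms: none
Why: In this intramolecular Mitsunobu etherification the phenoxide (pKa about 7.5) displaces the C8 oxyphosphonium in a 6-exo-tet SN2 with inversion (C8 S→R), so the two inversions on the trans-epoxide give the diequatorial trans-(2R,3R) ring.

**Step 10**
Reactants: 13, methyl 3,5-dihydroxybenzoate
Product: 14, methyl 3,5-bis(methoxymethoxy)benzoate
Conditions: MOMCl (3 equiv), i-Pr2NEt, CH2Cl2, 0 °C → rt
Reagents that add atoms: MOMCl, COCCl
Why: Williamson-type MOM protection of both phenols gives groups that are stable to hydride, Arbuzov heating and HWE base and that are removed together with the syringyl MOM.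

**Step 11**
Reactants: 14
Product: 15, [3,5-bis(methoxymethoxy)phenyl]methanol
Conditions: LiAlH4, THF, 0 °C
Reagents that add atoms: none
Why: This is a standard hydride reduction of a benzoate ester, to which MOM ethers are inert.

**Step 12**
Reactants: 15
Product: 16, 1-(bromomethyl)-3,5-bis(methoxymethoxy)benzene
Conditions: CBr4, PPh3, CH2Cl2, 0 °C
Reagents that add atoms: carbon tetrabromide, BrC(Br)(Br)Br
Why: The Appel bromination runs under essentially neutral conditions, so the acid-labile MOM groups survive.

**Step 13**
Reactants: 16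
Product: 17, diethyl [3,5-bis(methoxymethoxy)benzyl]phosphonate
Conditions: P(OEt)3, neat, 130 °C
Reagents that add atoms: triethyl phosphite, CCOP(OCC)OCC
Why: The Michaelis–Arbuzov reaction of a primary benzylic bromide is high-yielding and neutral.

**Step 14**
Reactants: 12; 17 (1.4 equiv)
Product: 18, [(2R,3R)-6-{(E)-2-[3,5-bis(methoxymethoxy)phenyl]ethenyl}-3-[3,5-dimethoxy-4-(methoxymethoxy)phenyl]-2,3-dihydro-1,4-benzodioxin-2-yl]methyl acetate
Conditions: 17, NaH (1.3 equiv), 15-crown-5 (cat.), THF, 0 °C, 30 min; then 12, 0 °C → rt
Reagents that add atoms: 17 (reactant), CCOP(=O)(Cc1cc(OCOC)cc(OCOC)c1)OCC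
Why: Horner–Wadsworth–Emmons olefination with a benzylic phosphonate gives the E-stilbene (>20:1), and because phosphonate is kept in excess over NaH no free base attacks the acetate (any acetate lost converges in step 15) and neither stereocentre is acidic.

**Step 15**
Reactants: 18
Product: 19, [(2R,3R)-6-{(E)-2-[3,5-bis(methoxymethoxy)phenyl]ethenyl}-3-[3,5-dimethoxy-4-(methoxymethoxy)phenyl]-2,3-dihydro-1,4-benzodioxin-2-yl]methanol
Conditions: K2CO3 (0.5 equiv), MeOH/THF, rt
Reagents that add atoms: none
Why: This base-catalysed transesterification (methanolysis) of a primary acetate is safe because all phenols are still masked, so no phenoxide can open the ring through a quinone methide.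

**Step 16**
Reactants: 19
Product: 20, 5-{(E)-2-[(2R,3R)-3-(4-hydroxy-3,5-dimethoxyphenyl)-2-(hydroxymethyl)-2,3-dihydro-1,4-benzodioxin-6-yl]ethenyl}benzene-1,3-diol
Conditions: 2 M aq HCl, MeOH/THF, 45 °C, Ar, dark
Reagents that add atoms: none
Why: Brønsted-acid acetal cleavage removes the three aryl MOM groups (formaldehyde is trapped as methylal), and since C8 cannot ionise and any reversible ionisation at benzylic C7 re-closes to the more stable trans ring, the (2R,3R) configuration and the E-alkene are retained.

## Compound list
| No. | Name | SMILES | Role |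
|---|---|---|---|
| 1 | syringaldehyde | COc1cc(C=O)cc(OC)c1O | starting material |
| 2 | 3,5-dimethoxy-4-(MOM-oxy)benzaldehyde | COCOc1c(OC)cc(C=O)cc1OC | intermediate |
| 3 | triethyl phosphonoacetate | CCOC(=O)CP(=O)(OCC)OCC | starting material |
| 4 | ethyl (E)-cinnamate derivative | CCOC(=O)/C=C/c1cc(OC)c(OCOC)c(OC)c1 | intermediate |
| 5 | MOM-sinapyl alcohol | OC/C=C/c1cc(OC)c(OCOC)c(OC)c1 | intermediate |
| 6 | (2S,3S)-epoxy alcohol | OC[C@@H]1O[C@H]1c2cc(OC)c(OCOC)c(OC)c2 | intermediate |
| 7 | 3,4-dihydroxybenzaldehyde | O=Cc1ccc(O)c(O)c1 | starting material |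
| 8 | 4-(allyloxy)-3-hydroxybenzaldehyde | C=CCOc1ccc(C=O)cc1O | intermediate |
| 9 | (7R,8S)-aryl ether diol, O4'-allyl | OC[C@H](O)[C@H](Oc1cc(C=O)ccc1OCC=C)c2cc(OC)c(OCOC)c(OC)c2 | intermediate |
| 10 | (7R,8S)-phenol diol | OC[C@H](O)[C@H](Oc1cc(C=O)ccc1O)c2cc(OC)c(OCOC)c(OC)c2 | intermediate |
| 11 | (7R,8S)-9-O-acetate | CC(=O)OC[C@H](O)[C@H](Oc1cc(C=O)ccc1O)c2cc(OC)c(OCOC)c(OC)c2 | intermediate |
| 12 | (2R,3R)-benzodioxane aldehyde acetate | COCOc1c(OC)cc(cc1OC)[C@H]2Oc3cc(C=O)ccc3O[C@@H]2COC(C)=O | intermediate |
| 13 | methyl 3,5-dihydroxybenzoate | COC(=O)c1cc(O)cc(O)c1 | starting material |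
| 14 | methyl 3,5-bis(MOM-oxy)benzoate | COCOc1cc(cc(OCOC)c1)C(=O)OC | intermediate |
| 15 | 3,5-bis(MOM-oxy)benzyl alcohol | COCOc1cc(CO)cc(OCOC)c1 | intermediate |
| 16 | 3,5-bis(MOM-oxy)benzyl bromide | COCOc1cc(CBr)cc(OCOC)c1 | intermediate |
| 17 | diethyl 3,5-bis(MOM-oxy)benzylphosphonate | CCOP(=O)(Cc1cc(OCOC)cc(OCOC)c1)OCC | intermediate |
| 18 | tri-MOM 9-acetate derivative of the target | COCOc1c(OC)cc(cc1OC)[C@H]2Oc3cc(/C=C/c4cc(OCOC)cc(OCOC)c4)ccc3O[C@@H]2COC(C)=O | intermediate |
| 19 | tri-MOM derivative of the target | COCOc1c(OC)cc(cc1OC)[C@H]2Oc3cc(/C=C/c4cc(OCOC)cc(OCOC)c4)ccc3O[C@@H]2CO | intermediate |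
| 20 | 5-{(E)-2-[(2R,3R)-3-(4-hydroxy-3,5-dimethoxyphenyl)-2-(hydroxymethyl)-2,3-dihydro-1,4-benzodioxin-6-yl]ethenyl}benzene-1,3-diol | COc1cc([C@H]2Oc3cc(/C=C/c4cc(O)cc(O)c4)ccc3O[C@@H]2CO)cc(OC)c1O | target |

## Step count
- Total steps: 16.
- Longest linear sequence: 11 steps (1–4, 6–9, 14–16).

## Steps most likely to fail

**1. Step 6, opening of the electron-rich, acid-labile epoxide 6.**
- Risks: Payne rearrangement followed by attack at C9, partial SN1 epimerisation at C7, or decomposition of 6.
- Fallback: form the C8–OAr bond before any stereocentre exists.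
  - O-alkylate 3-bromo-4-hydroxybenzaldehyde (as its acetal) with the α-bromo-β-keto ester made from MOM-acetosyringone.
  - Set both centres in one dynamic kinetic reduction to the syn hydroxy ester, using a ketoreductase or Ru–TsDPEN transfer hydrogenation.
  - Reduce the ester, mask the primary OH, and close the ring by intramolecular Cu- or Pd-catalysed aryl C–O coupling, which breaks no bond at a stereocentre.

**2. Step 9, Mitsunobu closure at a hindered secondary carbinol.**
- Risks: elimination, or acetate neighbouring-group participation that leads to the cis ring or a seven-membered ring.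
- Fallback: form the aryl–O bond instead of the alkyl–O bond.
  - Open 6 with 4-fluoro-3-hydroxybenzaldehyde and acetylate C9–OH with the lipase.
  - Invert C8 intermolecularly (Mitsunobu with 4-nitrobenzoic acid), methanolyse, and silylate the primary OH.
  - Close by intramolecular SNAr of the C8 alkoxide on the C–F para to CHO, which proceeds with retention and gives the same (2R,3R) ring.

**3. Step 16, acidic triple MOM removal.**
- Risks: solvolysis of the newly unmasked p-hydroxybenzyl aryl ether, or acid-induced reactions of the stilbene.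
- Fallback: change the protecting-group plan so the end-game is neutral.
  - Carry the syringyl and resorcinol phenols as allyl ethers, which the Sharpless epoxidation leaves untouched.
  - Mask the catechol 4-OH as a MOM ether and remove it with mild acid at the diol stage, before the stilbene exists and while the syringyl oxygen is still alkylated.
  - Finish with a global Pd(0)-catalysed deallylation.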